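## Analysis of the target

Euchrenone a16 (21) is a 5,7-dihydroxyflavanone. Ring A is a phloroglucinol-type benzene ring carrying the chelated 5-OH, the 7-OH and a prenyl group at C8. Ring C is the dihydropyranone (O1, C2, C3, C4=O, C4a, C8a). Ring B is the benzene ring of a 2,2-dimethylchroman bonded through its C6, with the dihydropyran as ring D.

The only stereocentre is C2, of (S) configuration, a benzylic carbon bonded to O1, to ring B and to the C3 methylene. It is fragile in two ways. The C2–O1 bond is β to the C4 ketone, so base opens ring C to a 2'-hydroxychalcone and recloses it without stereocontrol. Ring B has its ether oxygen para to C2, so acid can ionise the same bond.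

The prenyl group is a trisubstituted alkene that excludes hydrogenolysis, is attacked by electrophilic oxidants and cyclises onto the 7-OH under strong acid. The second difficulty is regiochemical: C6 and C8 of ring A are electronically alike, and only C8 may carry the prenyl group.

The route rests on one feature: C2 bears O1, ring B and a two-carbon unit (C3–C4). It is therefore the branched carbon of a 1-arylallyl aryl ether whose vinyl group stands for C3 and C4. In ring A the two positions ortho to O1 are C8 (prenyl) and C4a.

## Retrosynthetic reasoning

**Deprotection, 21 to 20.** The two phenols are unmasked last from the bis(methoxymethyl) ether 20. Acetal protection survives base, organometallics, borane and oxidants, and it comes off under mild acid, so the finished flavanone never meets base.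

**C4–C4a bond, 20 to 18.** Ring C is opened at C4–C4a, giving the (S)-3-aryloxy-3-arylpropanoic acid 18. The cut is made here because C4a is the only unsubstituted carbon ortho to O1 and is activated by three oxygens. An intramolecular acylation can therefore close only the six-membered ring at this carbon, and the prenyl group ends at C8 without any regiochemical decision. The forward reaction must acylate without ionising the C2–O1 bond.

**Oxidation level, 18 to 16 to 14.** The CH2–CO2H unit is traced to a vinyl group through the primary alcohol 16. This turns the acid into the (S)-1-arylallyl aryl ether 14, in which C3 and C4 are the two alkene carbons. The forward steps must hydroborate the monosubstituted alkene in the presence of the prenyl group and oxidise the alcohol without eliminating the β-aryloxy group.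

**O1–C2 bond, 14 to 13 and 12.** This is the strategic cut. It separates ring A, as the phenoxide 13 of the prenylated phenol 7, from ring B, as the linear cinnamyl-type carbonate 12. An iridium-catalysed allylic etherification forms the bond at the aryl-bearing allyl terminus and sets C2 by catalyst control. No other disconnection creates the stereocentre from two achiral fragments of this simplicity, and none forms it before the C4 carbonyl exists.

**Prenyl C–C bond, 7 to 6 to 2 and 5.** The prenyl group of 7 is traced to the tertiary 1,1-dimethylallyl ether 6 by an aromatic Claisen rearrangement. Both ortho positions of 6 are equivalent, so only one phenol can form, and the allyl inversion delivers the linear prenyl group. Ether 6 comes from the symmetric phenol 2 and the tertiary carbonate 5, which derive from 1 and 3.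

**Alkene of the electrophile, 12 to 11 to 10 to 8 and 9.** Carbonate 12 is traced through allylic alcohol 11 and ester 10 to aldehyde 8 and phosphonate 9. An E-selective olefination fixes the alkene geometry that the allyl complex needs.

## Alternatives that were turned down

**Alternative 1: carbenoid C–H insertion closing ring C at C2–C3.**
- Disconnection: C2–C3. The precursor is the diazoketone A1, in which C3 is the diazo carbon and C2 is the methylene of a (2,2-dimethylchroman-6-yl)methyl ether on O1.
- Forward key step: a chiral dirhodium carbenoid inserts into one of the two enantiotopic benzylic C–H bonds. This closes ring C and sets C2 in one step to give the bis-silyl flavanone A2, which is then desilylated.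
- For: ring and stereocentre are formed together. The C–H bond is activated by the adjacent oxygen and by the para-oxygenated arene. Fluoride-labile silyl ethers allow a non-acidic end.
- Against: the closure is a 1,6-insertion of an acceptor-only aryl ketone carbenoid, a class with weak enantiotopic discrimination. The carbenoid sits ideally for attack on the lone pair of O1, and the resulting five-membered oxonium ylide would shift the very stabilised para-alkoxybenzyl group to give a benzofuranone instead. Cyclopropanation of the prenyl alkene and arene addition also compete. A1 needs a fully substituted benzoic acid, at least six steps.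
- Comparison: it is stronger after the key step, with one deprotection against four operations here. The chosen route offers a key step whose regio- and enantioselectivity belong to a well-understood catalyst class, and its later steps are ordinary functional-group chemistry.

**Alternative 2: para-Claisen–Cope shift of a 5-O-prenyl ether to C8.**
- Disconnection: the C8–C1'' bond of the prenyl group. The precursor is the 5-O-prenyl ether A3 of the (S)-flavanone, with the 7-OH as acetate.
- Forward key step: a lanthanide β-diketonate Lewis acid promotes the Claisen shift to C6 and the Cope shift on to C8, giving A4 after enolisation. Acetate removal follows.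
- For: the prenyl group is introduced last, so no prenylated building block is needed and no alkene chemoselectivity arises earlier. The free 5-OH emerges directly.
- Against: the key step does nothing for C2, so an enantioenriched flavanone must first be made by a separate asymmetric step. That stereocentre must then survive alkylation of the chelated 5-OH, heating with a Lewis acid bound to the C4/C5 oxygen pair, and acetate cleavage under conditions close to those that open ring C. The shift is not regiospecific, because enolisation of the first dienone before the Cope step leaves the 6-(1,1-dimethylallyl) isomer.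
- Comparison: it is stronger in the lateness and flexibility of prenyl introduction. The chosen route fixes both C2 and the prenyl position by construction and never heats or basifies the finished flavanone.

**Alternative 3: asymmetric conjugate arylation of an 8-prenylchromone.**
- Disconnection: C2–C1'. The precursors are chromone A5 and boronic acid A6.
- Forward key step: a chiral rhodium catalyst transmetalates with A6 and the arylrhodium adds to C2 of A5 with enantioface control. Protonation of the rhodium enolate gives A7, which is the same structure as compound 20 of the chosen route.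
- For: it is the most convergent and the shortest plan, roughly five steps to A5, then the key step and deprotection. The reaction type is known for chromones.
- Against: a 5,7-dioxygenated chromone is an electron-rich, doubly donor-substituted acceptor, and the C5 substituent peri to the carbonyl hinders catalyst binding, so this is the least reactive chromone class. The electron-rich A6 is prone to protodeboronation. The rhodium enolate can expel the O1 phenoxide and open ring C, which costs yield and ee.
- Comparison: it is stronger in step count and convergence. The chosen route forms the stereocentre before the C4 carbonyl exists, so no enolate or retro-Michael channel is open at the enantio-determining step, and its key step does not depend on a deactivated acceptor.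

Key step: step 8

Assumption: the (Sa,Sc,Sc) ligand is assigned to the (S) ether from the usual sense of induction of this catalyst family with cinnamyl carbonates. If the first run gives the opposite sense, the mirror-image ligand is used.

## Route

Step 1
Reactants: 1 phloroglucinol (benzene-1,3,5-triol)
Product: 2 3,5-bis(methoxymethoxy)phenol
Conditions: MOMCl (2.1 equiv), i-Pr2NEt (2.5 equiv), DMF, 0 °C → rt
Reagents that add atoms: chloromethyl methyl ether, COCCl
Why: Williamson-type O-alkylation of a threefold-symmetric triol; all three hydroxyls are equivalent, so only one bis-ether can form, and it should be the main fraction of the statistical mixture, with the mono-ether resubmitted.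

Step 2
Reactants: 3 2-methylbut-3-en-2-ol
Product: 5 methyl 2-methylbut-3-en-2-yl carbonate, via lithium 2-methylbut-3-en-2-olate 4 (not isolated)
Conditions: n-BuLi, THF, −78 → 0 °C; ClCO2Me, −78 °C → rt
Reagents that add atoms: methyl chloroformate, COC(=O)Cl
Why: O-acylation of a preformed tertiary lithium alkoxide with a chloroformate; the alkoxide is made first because the hindered tertiary alcohol is acylated too slowly under amine catalysis.

Step 3
Reactants: 2 3,5-bis(methoxymethoxy)phenol; 5 methyl 2-methylbut-3-en-2-yl carbonate
Product: 6 1,3-bis(methoxymethoxy)-5-[(2-methylbut-3-en-2-yl)oxy]benzene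
Conditions: Pd(PPh3)4 (2 mol %), THF, 0 °C
Reagents that add atoms: none
Why: Tsuji–Trost allylic etherification; zerovalent palladium ionises 5 with loss of CO2 to a 1,1-dimethylallyl complex of divalent palladium and methoxide, which deprotonates 2. At 0 °C the phenoxide should add at the more substituted terminus to give the tertiary ether as the kinetic product, and the reaction is stopped before the catalyst equilibrates it to the linear ether.

Step 4
Reactants: 6 1,3-bis(methoxymethoxy)-5-[(2-methylbut-3-en-2-yl)oxy]benzene
Product: 7 3,5-bis(methoxymethoxy)-2-(3-methylbut-2-en-1-yl)phenol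
Conditions: degassed xylenes, 130 °C
Reagents that add atoms: none
Why: Aromatic Claisen rearrangement ([3,3]-sigmatropic shift) followed by tautomerisation; the allyl inversion turns the 1,1-dimethylallyl ether into a linear prenyl group on carbon, and the two ortho positions of 6 are equivalent, so a single ortho-prenylphenol should result.

Step 5
Reactants: 8 2,2-dimethylchroman-6-carbaldehyde; 9 triethyl phosphonoacetate
Product: 10 ethyl (E)-3-(2,2-dimethylchroman-6-yl)acrylate
Conditions: LiCl, DBU, MeCN, rt
Reagents that add atoms: none
Why: Horner–Wadsworth–Emmons olefination with a stabilised phosphonate; with an aromatic aldehyde the reversible addition and syn-elimination should give the E-alkene almost exclusively.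

Step 6
Reactants: 10 ethyl (E)-3-(2,2-dimethylchroman-6-yl)acrylate
Product: 11 (E)-3-(2,2-dimethylchroman-6-yl)prop-2-en-1-ol
Conditions: i-Bu2AlH (2.5 equiv), CH2Cl2, −78 °C; aq. potassium sodium tartrate
Reagents that add atoms: none
Why: 1,2-reduction of the conjugated ester by the aluminium hydride leaves the alkene untouched; the tartrate work-up avoids acid, to which the para-alkoxycinnamyl alcohol is sensitive.

Step 7
Reactants: 11 (E)-3-(2,2-dimethylchroman-6-yl)prop-2-en-1-ol
Product: 12 (E)-3-(2,2-dimethylchroman-6-yl)allyl methyl carbonate
Conditions: ClCO2Me, pyridine, CH2Cl2, 0 °C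
Reagents that add atoms: methyl chloroformate, COC(=O)Cl
Why: Acylation of a primary allylic alcohol with a chloroformate under pyridine; the methyl carbonate is the standard leaving group for iridium allyl chemistry because it releases CO2 and methoxide on ionisation.

Step 8
Reactants: 7 3,5-bis(methoxymethoxy)-2-(3-methylbut-2-en-1-yl)phenol; 12 (E)-3-(2,2-dimethylchroman-6-yl)allyl methyl carbonate
Product: 14 (S)-6-{1-[3,5-bis(methoxymethoxy)-2-(3-methylbut-2-en-1-yl)phenoxy]allyl}-2,2-dimethylchroman, via lithium 3,5-bis(methoxymethoxy)-2-prenylphenoxide 13 (not isolated)
Conditions: 7 (1.5 equiv), n-BuLi, THF, 0 °C; then 12, [Ir(cod)Cl]2 (2 mol %), (Sa,Sc,Sc)-O,O'-(1,1'-binaphthalene-2,2'-diyl) N,N-bis(1-phenylethyl)phosphoramidite (4 mol %, preactivated with n-PrNH2), THF, rt → 40 °C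
Reagents that add atoms: none
Why: This is an iridium-catalysed enantioselective allylic etherification, and the closest known reaction type is the reaction of lithium aryloxides with cinnamyl carbonates under iridium–phosphoramidite catalysis to give branched 1-arylallyl aryl ethers. [Ir(cod)Cl]2 and the ligand give, after cyclometalation at a methyl group of the ligand, a monovalent iridacycle that ionises 12 with loss of CO2 and methoxide to an allyl complex of trivalent iridium. Phenoxide 13 attacks from outside the coordination sphere, anti to the metal, at the aryl-bearing terminus, forming the O1–C2 bond; no ring is closed. The C2 stereocentre is set by the catalyst alone: the chiral iridacycle fixes which face of the allyl ligand is bound, so the nucleophile reaches only the opposite face. The step needs branched over linear selectivity, O- over C-allylation and enantiofacial control. The first is intrinsic to iridium and is reinforced by the para-oxygenated ring B, which places more positive charge on the benzylic terminus. The lithium counter-ion in THF should keep the ambident phenoxide reacting at oxygen, its single ortho substituent lies within the steric range of this reaction, and the acetals are inert to the basic medium. Because 14 is itself an ionisable 1-arylallyl ether, the reaction is stopped at full conversion of 12 so that ee is not eroded and the linear ether does not build up.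

Step 9
Reactants: 14 (S)-6-{1-[3,5-bis(methoxymethoxy)-2-(3-methylbut-2-en-1-yl)phenoxy]allyl}-2,2-dimethylchroman
Product: 16 (S)-3-[3,5-bis(methoxymethoxy)-2-(3-methylbut-2-en-1-yl)phenoxy]-3-(2,2-dimethylchroman-6-yl)propan-1-ol, via B-alkyl-9-borabicyclo[3.3.1]nonane adduct 15 (not isolated)
Conditions: 9-BBN (1.5 equiv), THF, 0 °C → rt; aq. NaOH, H2O2, 0 °C
Reagents that add atoms: hydrogen peroxide, OO
Why: Anti-Markovnikov hydroboration–oxidation; the bulky dialkylborane reacts with the monosubstituted vinyl group far faster than with the trisubstituted prenyl alkene. Boron ends on the terminal carbon, γ to the ether oxygen, so no β-elimination is possible, and C2 is not involved.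

Step 10
Reactants: 16 (S)-3-[3,5-bis(methoxymethoxy)-2-(3-methylbut-2-en-1-yl)phenoxy]-3-(2,2-dimethylchroman-6-yl)propan-1-ol
Product: 18 (S)-3-[3,5-bis(methoxymethoxy)-2-(3-methylbut-2-en-1-yl)phenoxy]-3-(2,2-dimethylchroman-6-yl)propanoic acid, via β-aryloxy aldehyde 17 (not isolated)
Conditions: TEMPO (20 mol %), PhI(OAc)2 (2.5 equiv), MeCN/aq. pH 7 phosphate buffer, rt
Reagents that add atoms: water, O
Why: Nitroxyl-catalysed oxidation with trivalent iodine as terminal oxidant: the oxoammonium ion oxidises the alcohol to the aldehyde and then the aldehyde hydrate to the acid. The near-neutral, chlorine-free medium should spare the prenyl alkene, the acetals and ring A, and it offers no base that could eliminate the β-aryloxy group from 17.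

Step 11
Reactants: 18 (S)-3-[3,5-bis(methoxymethoxy)-2-(3-methylbut-2-en-1-yl)phenoxy]-3-(2,2-dimethylchroman-6-yl)propanoic acid
Product: 20 (S)-2-(2,2-dimethylchroman-6-yl)-5,7-bis(methoxymethoxy)-8-(3-methylbut-2-en-1-yl)chroman-4-one, via mixed trifluoroacetic anhydride 19 (not isolated)
Conditions: (CF3CO)2O (1.5 equiv), CH2Cl2 (0.02 M), 0 °C; aq. NaHCO3 quench
Reagents that add atoms: none
Why: Intramolecular Friedel–Crafts acylation through the mixed anhydride; C4a is ortho to O1 and to the C5 oxygen and para to the C7 oxygen, so it should acylate without a Lewis acid. The tether allows only six-membered closure at C4a, since C8 is blocked by the prenyl group and C6 is out of reach, and ring B offers only positions meta to its oxygen. Low temperature and high dilution keep the acid concentration low enough to leave the C2–O1 bond and the acetals intact.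

Step 12
Reactants: 20 (S)-2-(2,2-dimethylchroman-6-yl)-5,7-bis(methoxymethoxy)-8-(3-methylbut-2-en-1-yl)chroman-4-one
Product: 21 euchrenone a16, (S)-2-(2,2-dimethylchroman-6-yl)-5,7-dihydroxy-8-(3-methylbut-2-en-1-yl)chroman-4-one
Conditions: 3 M aq. HCl, MeOH, 45 °C, short reaction time
Reagents that add atoms: none
Why: Acid-catalysed acetal methanolysis; the C5 acetal, assisted by chelation to the C4 carbonyl, should leave first and the C7 acetal second. Mild temperature and short exposure are chosen to avoid cyclisation of the prenyl group onto the 7-OH and ionisation at C2, and no base is used after ring closure.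

## Compound list

1 | phloroglucinol | Oc1cc(O)cc(O)c1 | starting material
2 | 3,5-bis(methoxymethoxy)phenol | COCOc1cc(O)cc(OCOC)c1 | intermediate
3 | 2-methylbut-3-en-2-ol | CC(C)(O)C=C | starting material
4 | lithium 2-methylbut-3-en-2-olate | [Li+].CC(C)([O-])C=C | intermediate (not isolated)
5 | methyl 2-methylbut-3-en-2-yl carbonate | COC(=O)OC(C)(C)C=C | intermediate
6 | 1,3-bis(methoxymethoxy)-5-[(2-methylbut-3-en-2-yl)oxy]benzene | C=CC(C)(C)Oc1cc(OCOC)cc(OCOC)c1 | intermediate
7 | 3,5-bis(methoxymethoxy)-2-(3-methylbut-2-en-1-yl)phenol | CC(C)=CCc1c(O)cc(OCOC)cc1OCOC | intermediate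
8 | 2,2-dimethylchroman-6-carbaldehyde | CC1(C)CCc2cc(C=O)ccc2O1 | starting material
9 | triethyl phosphonoacetate | CCOC(=O)CP(=O)(OCC)OCC | starting material
10 | ethyl (E)-3-(2,2-dimethylchroman-6-yl)acrylate | CCOC(=O)/C=C/c1ccc2c(c1)CCC(C)(C)O2 | intermediate
11 | (E)-3-(2,2-dimethylchroman-6-yl)prop-2-en-1-ol | OC/C=C/c1ccc2c(c1)CCC(C)(C)O2 | intermediate
12 | (E)-3-(2,2-dimethylchroman-6-yl)allyl methyl carbonate | COC(=O)OC/C=C/c1ccc2c(c1)CCC(C)(C)O2 | intermediate
13 | lithium 3,5-bis(methoxymethoxy)-2-(3-methylbut-2-en-1-yl)phenoxide | [Li+].CC(C)=CCc1c([O-])cc(OCOC)cc1OCOC | intermediate (not isolated)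
14 | (S)-6-{1-[3,5-bis(methoxymethoxy)-2-(3-methylbut-2-en-1-yl)phenoxy]allyl}-2,2-dimethylchroman | CC(C)=CCc1c(OCOC)cc(OCOC)cc1O[C@H](c1ccc3c(c1)CCC(C)(C)O3)C=C | intermediate
15 | (S)-B-alkyl-9-borabicyclo[3.3.1]nonane adduct of 14 (boron on the terminal carbon) | CC(C)=CCc1c(OCOC)cc(OCOC)cc1O[C@H](c1ccc3c(c1)CCC(C)(C)O3)CCB1C2CCCC1CCC2 | intermediate (not isolated)
16 | (S)-3-[3,5-bis(methoxymethoxy)-2-(3-methylbut-2-en-1-yl)phenoxy]-3-(2,2-dimethylchroman-6-yl)propan-1-ol | CC(C)=CCc1c(OCOC)cc(OCOC)cc1O[C@H](c1ccc3c(c1)CCC(C)(C)O3)CCO | intermediate
17 | (S)-3-[3,5-bis(methoxymethoxy)-2-(3-methylbut-2-en-1-yl)phenoxy]-3-(2,2-dimethylchroman-6-yl)propanal | CC(C)=CCc1c(OCOC)cc(OCOC)cc1O[C@H](c1ccc3c(c1)CCC(C)(C)O3)CC=O | intermediate (not isolated)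
18 | (S)-3-[3,5-bis(methoxymethoxy)-2-(3-methylbut-2-en-1-yl)phenoxy]-3-(2,2-dimethylchroman-6-yl)propanoic acid | CC(C)=CCc1c(OCOC)cc(OCOC)cc1O[C@H](c1ccc3c(c1)CCC(C)(C)O3)CC(=O)O | intermediate
19 | mixed anhydride of 18 with trifluoroacetic acid | CC(C)=CCc1c(OCOC)cc(OCOC)cc1O[C@H](c1ccc3c(c1)CCC(C)(C)O3)CC(=O)OC(=O)C(F)(F)F | intermediate (not isolated)
20 | (S)-2-(2,2-dimethylchroman-6-yl)-5,7-bis(methoxymethoxy)-8-(3-methylbut-2-en-1-yl)chroman-4-one | CC(C)=CCc1c(OCOC)cc(OCOC)c2c1O[C@H](c1ccc3c(c1)CCC(C)(C)O3)CC2=O | intermediate
21 | euchrenone a16 | CC(C)=CCc1c(O)cc(O)c2c1O[C@H](c1ccc3c(c1)CCC(C)(C)O3)CC2=O | target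

## Step count and least certain steps

Total: 12 steps. Longest linear sequence: 8 steps (1, 3, 4, 8, 9, 10, 11, 12 from phloroglucinol; equally 5 to 12 from aldehyde 8).

**Step 8 (key step).** The ambident phloroglucinol-type phenoxide may alkylate through a ring carbon instead of oxygen. The ortho-substituted nucleophile may react so slowly that carbonate exchange takes over. The product may re-ionise on the catalyst, which would erode ee and give the linear ether. The fallback sets out from 7 and 11 and returns at 14, delivering the phenoxide inside an ion pair instead of as a free lithium salt. Alcohol 11 is treated with 1,1'-carbonyldiimidazole to give (E)-3-(2,2-dimethylchroman-6-yl)allyl 1H-imidazole-1-carboxylate F1. F1 is coupled with 7 under catalytic DBU to give the mixed aryl allyl carbonate F2. F2 is then decarboxylated with [CpRu(MeCN)3]PF6 and a chiral pyridine–oxazoline ligand in THF. The allylruthenium–phenoxide ion pair should recombine at the benzylic terminus to give 14. This is a decarboxylative allylic etherification of the known ruthenium-catalysed type.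

**Step 11.** The trifluoroacetic acid released may ionise the para-alkoxybenzylic C2–O1 bond, causing fragmentation or loss of configuration. It may also remove an acetal early, which would allow the prenyl group to cyclise. The anhydride may acylate C6 intermolecularly. The fallback sets out from 18 and returns at 20 and uses a base-buffered electrophile. Acid 18 is coupled with dimethylamine to the N,N-dimethylamide F3. F3 is activated with (CF3SO2)2O and 2-chloropyridine in CH2Cl2 at −78 → 0 °C, a Vilsmeier–Haack-type intramolecular acylation. C4a attacks the activated amide to give the cyclic iminium triflate F4, which aqueous NaHCO3 hydrolyses to 20.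

**Step 10.** The intermediate aldehyde may lose the aryloxide by β-elimination, which destroys the stereocentre. The trivalent iodine oxidant may attack the very electron-rich ring A. The fallback sets out from 16 and returns at 18 in two separate stages with different oxidants. Dess–Martin periodinane, buffered with NaHCO3 in CH2Cl2, gives aldehyde 17, which is used without chromatography. NaClO2 and NaH2PO4 in t-BuOH/H2O with a large excess of 2-methylbut-2-ene then give 18. This fallback makes no compound outside the list (F0).

**Step 12.** The prenyl group may cyclise onto the freed 7-OH under acid, and ring C may open and reclose at C2 with partial racemisation. The fallback sets out from 20 and returns at 21 by silyl transfer instead of Brønsted acid hydrolysis. Me3SiOSO2CF3 with 2,2'-bipyridyl in CH2Cl2 at 0 °C converts both aryl acetals, through pyridinium intermediates, into the bis(trimethylsilyl) ether F5. Water at neutral pH cleaves F5 to 21.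

**Step 3.** The allylpalladium intermediate may be captured at a ring carbon, or the tertiary ether may isomerise to the linear prenyl ether, which would rearrange to the wrong C-substituent in step 4. The fallback sets out from 2 and returns at 6 and builds the tertiary ether without an allyl complex. Phenol 2 is alkylated with 3-chloro-3-methylbut-1-yne (K2CO3, KI, catalytic CuI, acetone) to the 1,1-dimethylpropargyl ether F6. Semihydrogenation of F6 (H2, Pd/CaCO3 poisoned with Pb(OAc)2, quinoline) gives 6.

## Further compounds

F1 | step 8 | (E)-3-(2,2-dimethylchroman-6-yl)allyl 1H-imidazole-1-carboxylate | O=C(OC/C=C/c1ccc2c(c1)CCC(C)(C)O2)n1ccnc1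
F2 | step 8 | (E)-3-(2,2-dimethylchroman-6-yl)allyl 3,5-bis(methoxymethoxy)-2-(3-methylbut-2-en-1-yl)phenyl carbonate | CC(C)=CCc1c(OC(=O)OC/C=C/c2ccc3c(c2)CCC(C)(C)O3)cc(OCOC)cc1OCOC
F3 | step 11 | (S)-3-[3,5-bis(methoxymethoxy)-2-(3-methylbut-2-en-1-yl)phenoxy]-3-(2,2-dimethylchroman-6-yl)-N,N-dimethylpropanamide | CC(C)=CCc1c(OCOC)cc(OCOC)cc1O[C@H](c1ccc3c(c1)CCC(C)(C)O3)CC(=O)N(C)C
F4 | step 11 | (S)-N-[2-(2,2-dimethylchroman-6-yl)-5,7-bis(methoxymethoxy)-8-(3-methylbut-2-en-1-yl)chroman-4-ylidene]-N-methylmethanaminium trifluoromethanesulfonate | CC(C)=CCc1c(OCOC)cc(OCOC)c2c1O[C@H](c1ccc3c(c1)CCC(C)(C)O3)CC2=[N+](C)C.[O-]S(=O)(=O)C(F)(F)F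
F0 | step 10 | none | none
F5 | step 12 | (S)-2-(2,2-dimethylchroman-6-yl)-8-(3-methylbut-2-en-1-yl)-5,7-bis(trimethylsilyloxy)chroman-4-one | CC(C)=CCc1c(O[Si](C)(C)C)cc(O[Si](C)(C)C)c2c1O[C@H](c1ccc3c(c1)CCC(C)(C)O3)CC2=O
F6 | step 3 | 1,3-bis(methoxymethoxy)-5-[(2-methylbut-3-yn-2-yl)oxy]benzene | C#CC(C)(C)Oc1cc(OCOC)cc(OCOC)c1
A1 | alternative 1 | 2-diazo-1-{2-[(2,2-dimethylchroman-6-yl)methoxy]-3-(3-methylbut-2-en-1-yl)-4,6-bis(triisopropylsilyloxy)phenyl}ethan-1-one | CC(C)=CCc1c(O[Si](C(C)C)(C(C)C)C(C)C)cc(O[Si](C(C)C)(C(C)C)C(C)C)c(C(=O)C=[N+]=[N-])c1OCc1ccc2c(c1)CCC(C)(C)O2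
A2 | alternative 1 | (S)-2-(2,2-dimethylchroman-6-yl)-8-(3-methylbut-2-en-1-yl)-5,7-bis(triisopropylsilyloxy)chroman-4-one | CC(C)=CCc1c(O[Si](C(C)C)(C(C)C)C(C)C)cc(O[Si](C(C)C)(C(C)C)C(C)C)c2c1O[C@H](c1ccc3c(c1)CCC(C)(C)O3)CC2=O
A3 | alternative 2 | (S)-7-acetoxy-2-(2,2-dimethylchroman-6-yl)-5-[(3-methylbut-2-en-1-yl)oxy]chroman-4-one | CC(=O)Oc1cc(OCC=C(C)C)c2c(c1)O[C@H](c1ccc3c(c1)CCC(C)(C)O3)CC2=O
A4 | alternative 2 | (S)-7-acetoxy-2-(2,2-dimethylchroman-6-yl)-5-hydroxy-8-(3-methylbut-2-en-1-yl)chroman-4-one | CC(C)=CCc1c(OC(C)=O)cc(O)c2c1O[C@H](c1ccc3c(c1)CCC(C)(C)O3)CC2=O
A5 | alternative 3 | 5,7-bis(methoxymethoxy)-8-(3-methylbut-2-en-1-yl)-4H-chromen-4-one | CC(C)=CCc1c(OCOC)cc(OCOC)c2c(=O)ccoc12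
A6 | alternative 3 | (2,2-dimethylchroman-6-yl)boronic acid | OB(O)c1ccc2c(c1)CCC(C)(C)O2
A7 | alternative 3 | (S)-2-(2,2-dimethylchroman-6-yl)-5,7-bis(methoxymethoxy)-8-(3-methylbut-2-en-1-yl)chroman-4-one | CC(C)=CCc1c(OCOC)cc(OCOC)c2c1O[C@H](c1ccc3c(c1)CCC(C)(C)O3)CC2=O
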